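**Retrosynthetic overview**
1. Target ⇐ one last operation: CrCl2-mediated intramolecular allylation of an enal by a (Z)-2-(bromomethyl)enoate. The C1–C2 bond closes the 14-membered ring and the alkoxide lactonises, so both rings and both C1/C2 stereocentres arise together.
2. Seco bromo-enal ⇐ two cross-metatheses on one diene: allyl end with methyl 2-(bromomethyl)acrylate, tertiary vinyl carbinol with (E)-3-methylhexa-2,5-dienal.
3. Diene ⇐ epoxy aldehyde by reagent-controlled allylboration (C13) and acetylation; epoxy aldehyde ⇐ Sharpless epoxidation (C11, C12) of a (Z)-allylic alcohol from Still–Gennari olefination.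
4. C8 comes from (S)-linalool (selective ozonolysis); the dienal from pent-1-en-4-yne by Negishi carboalumination.
5. Ring order: epoxide (step 5), then macrocycle and lactone together (step 13).

Assumption: (S)-(+)-linalool is taken as an inexpensive commercial chiral-pool material; atom labels C1–C17 follow cembranoid numbering of the target (C1–C14 ring, C15–C17 lactone carbons).

**Step 1**
Reactants: 1 (S)-(+)-linalool
Product: 2 triethyl{[(3S)-3,7-dimethylocta-1,6-dien-3-yl]oxy}silane
Conditions: Et3SiOTf, 2,6-lutidine, CH2Cl2, −78 → 0 °C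
Reagents that add atoms: triethylsilyl trifluoromethanesulfonate, CC[Si](CC)(CC)OS(=O)(=O)C(F)(F)F
Why: Silyl triflate etherification masks the tertiary C8 hydroxyl so that it cannot later add to the epoxide or the enoate; no stereocentre is touched.

**Step 2**
Reactants: 2 triethyl{[(3S)-3,7-dimethylocta-1,6-dien-3-yl]oxy}silane
Product: 4 (4S)-4-methyl-4-[(triethylsilyl)oxy]hex-5-enal, via secondary ozonide 3 (not isolated)
Conditions: O3, CH2Cl2, −78 °C, Sudan Red 7B end point; then PPh3, −78 °C → rt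
Reagents that add atoms: ozone, [O-][O+]=O
Why: Criegee ozonolysis is selective for the electron-rich trisubstituted alkene over the hindered vinyl group, and PPh3 reduces the ozonide to the aldehyde.

**Step 3**
Reactants: 4 (4S)-4-methyl-4-[(triethylsilyl)oxy]hex-5-enal; 5 ethyl 2-[bis(2,2,2-trifluoroethoxy)phosphoryl]propanoate
Product: 6 ethyl (2Z,6S)-2,6-dimethyl-6-[(triethylsilyl)oxy]octa-2,7-dienoate
Conditions: KN(SiMe3)2, 18-crown-6, THF, −78 °C
Reagents that add atoms: none
Why: Still–Gennari olefination gives the (Z)-2-methyl enoate under kinetic control, fixing the cis relation of C10 and C13 that the cis-epoxide needs.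

**Step 4**
Reactants: 6 ethyl (2Z,6S)-2,6-dimethyl-6-[(triethylsilyl)oxy]octa-2,7-dienoate
Product: 7 (2Z,6S)-2,6-dimethyl-6-[(triethylsilyl)oxy]octa-2,7-dien-1-ol
Conditions: i-Bu2AlH (2.5 equiv), CH2Cl2, −78 °C; Rochelle salt work-up
Reagents that add atoms: none
Why: 1,2-reduction of the enoate by i-Bu2AlH gives the allylic alcohol without changing alkene geometry or the silyl ether.

**Step 5**
Reactants: 7 (2Z,6S)-2,6-dimethyl-6-[(triethylsilyl)oxy]octa-2,7-dien-1-ol
Product: 8 [(2R,3S)-2-methyl-3-{(3S)-3-methyl-3-[(triethylsilyl)oxy]pent-4-en-1-yl}oxiran-2-yl]methanol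
Conditions: Ti(OiPr)4 (20 mol %), D-(−)-diethyl tartrate (24 mol %), t-BuOOH, 4 Å MS, CH2Cl2, −20 °C
Reagents that add atoms: tert-butyl hydroperoxide, CC(C)(C)OO
Why: Sharpless asymmetric epoxidation of the primary (Z)-allylic alcohol, in which D-(−)-tartrate delivers oxygen to the face that gives the (11S,12S) epoxide of the target while the vinyl silyl ether is inert.

**Step 6**
Reactants: 8 [(2R,3S)-2-methyl-3-{(3S)-3-methyl-3-[(triethylsilyl)oxy]pent-4-en-1-yl}oxiran-2-yl]methanol
Product: 9 (2S,3S)-2-methyl-3-{(3S)-3-methyl-3-[(triethylsilyl)oxy]pent-4-en-1-yl}oxirane-2-carbaldehyde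
Conditions: TEMPO (10 mol %), PhI(OAc)2, CH2Cl2, rt
Reagents that add atoms: none
Why: Oxoammonium (TEMPO) oxidation gives the aldehyde under near-neutral conditions, and the quaternary α-carbon cannot epimerise.

**Step 7**
Reactants: 9 (2S,3S)-2-methyl-3-{(3S)-3-methyl-3-[(triethylsilyl)oxy]pent-4-en-1-yl}oxirane-2-carbaldehyde
Product: 11 (1R)-1-[(2R,3S)-2-methyl-3-{(3S)-3-methyl-3-[(triethylsilyl)oxy]pent-4-en-1-yl}oxiran-2-yl]but-3-en-1-ol, via borinate ester 10 (not isolated)
Conditions: (+)-Ipc2BOMe [from (−)-α-pinene], allylMgBr, Et2O, 0 °C; then 9, −78 °C; then NaOH, H2O2, 0 °C → rt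
Reagents that add atoms: allylmagnesium bromide, C=CC[Mg]Br
Why: Brown asymmetric allylboration through a closed chair transition state, in which the (−)-α-pinene-derived reagent adds to the Re face of the aldehyde to give the 13R carbinol, matched with the Felkin–Anh preference (attack anti to the epoxide C–O bond).

**Step 8**
Reactants: 11 (1R)-1-[(2R,3S)-2-methyl-3-{(3S)-3-methyl-3-[(triethylsilyl)oxy]pent-4-en-1-yl}oxiran-2-yl]but-3-en-1-ol
Product: 13 (1R)-1-[(2S,3S)-3-[(3S)-3-hydroxy-3-methylpent-4-en-1-yl]-2-methyloxiran-2-yl]but-3-en-1-yl acetate, via silyl ether acetate 12 (not isolated)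
Conditions: Ac2O, pyridine, DMAP (5 mol %), CH2Cl2, 0 °C → rt; MeOH quench; then HF·pyridine, THF, 0 °C → rt
Reagents that add atoms: acetic anhydride, CC(=O)OC(C)=O
Why: DMAP-catalysed acylation of the only free hydroxyl installs the C13 acetate, and buffered fluoride then cleaves the Si–O bond to free the tertiary alcohol without opening the epoxide.

**Step 9**
Reactants: 13 (1R)-1-[(2S,3S)-3-[(3S)-3-hydroxy-3-methylpent-4-en-1-yl]-2-methyloxiran-2-yl]but-3-en-1-yl acetate; 14 methyl 2-(bromomethyl)prop-2-enoate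
Product: 15 methyl (2Z,5R)-5-(acetyloxy)-2-(bromomethyl)-5-[(2S,3S)-3-[(3S)-3-hydroxy-3-methylpent-4-en-1-yl]-2-methyloxiran-2-yl]pent-2-enoate
Conditions: 14 (5 equiv), second-generation Hoveyda–Grubbs catalyst RuCl2(H2IMes)(=CH-C6H4-2-OiPr) (10 mol %), CH2Cl2, 40 °C
Reagents that add atoms: none
Why: Olefin cross-metathesis of the unhindered allyl terminus with the 1,1-disubstituted acrylate (the tertiary vinyl carbinol is too hindered to couple with it) gives the thermodynamic enoate with the chain cis to CH2Br.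

**Step 10**
Reactants: 16 pent-1-en-4-yne
Product: 19 (2E)-3-methylhexa-2,5-dien-1-ol, via alkenyldimethylalane 17 (not isolated), via lithium alkenylalanate 18 (not isolated)
Conditions: AlMe3 (2 equiv), Cp2ZrCl2 (20 mol %), CH2Cl2, 0 °C → rt; evaporate; n-BuLi, THF, −78 °C; (CH2O)n, → rt
Reagents that add atoms: trimethylaluminium, C[Al](C)C; formaldehyde (as paraformaldehyde), C=O
Why: Negishi zirconium-catalysed syn-carboalumination puts methyl on the internal alkyne carbon, and the alanate is hydroxymethylated with retention to give the (E)-allylic alcohol.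

**Step 11**
Reactants: 19 (2E)-3-methylhexa-2,5-dien-1-ol
Product: 20 (2E)-3-methylhexa-2,5-dienal
Conditions: MnO2 (15 equiv), CH2Cl2, rt
Reagents that add atoms: none
Why: MnO2 oxidises the allylic alcohol chemoselectively to the enal without moving the skipped diene into conjugation.

**Step 12**
Reactants: 15 methyl (2Z,5R)-5-(acetyloxy)-2-(bromomethyl)-5-[(2S,3S)-3-[(3S)-3-hydroxy-3-methylpent-4-en-1-yl]-2-methyloxiran-2-yl]pent-2-enoate; 20 (2E)-3-methylhexa-2,5-dienal
Product: 21 methyl (2Z,5R)-5-(acetyloxy)-2-(bromomethyl)-5-[(2S,3S)-3-[(3S,4E,7E)-3-hydroxy-3,7-dimethyl-9-oxonona-4,7-dien-1-yl]-2-methyloxiran-2-yl]pent-2-enoate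
Conditions: 20 (4 equiv), second-generation Hoveyda–Grubbs catalyst RuCl2(H2IMes)(=CH-C6H4-2-OiPr) (10 mol %), 1,4-benzoquinone (10 mol %), CH2Cl2, 40 °C
Reagents that add atoms: none
Why: Olefin cross-metathesis between the unprotected tertiary allylic alcohol and an excess of the allyl-type terminal alkene gives the (E)-C6=C7 alkene, while the trisubstituted alkenes stay out.

**Step 13**
Reactants: 21 methyl (2Z,5R)-5-(acetyloxy)-2-(bromomethyl)-5-[(2S,3S)-3-[(3S,4E,7E)-3-hydroxy-3,7-dimethyl-9-oxonona-4,7-dien-1-yl]-2-methyloxiran-2-yl]pent-2-enoate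
Product: 24 (1S,2S,3E,6E,8S,11S,12S,13R)-13-acetoxy-11,12-epoxy-8-hydroxycembra-3,6,15(17)-trien-16,2-olide (CNP0288879.2), via allylchromium dichloride 22 (not isolated), via chromium alkoxide 23 (not isolated)
Conditions: CrCl2 (10 equiv), THF, 25 °C, 21 added by syringe pump over 12 h (final 2 mM); then 40 °C, 2 h
Reagents that add atoms: none
Why: Nozaki–Hiyama-type (chromium Barbier) intramolecular allylation, in which the allylchromium adds through its γ-carbon (C1) to the enal in a chair transition state with the (Z)-type chain axial to give the syn alkoxide, which acylates itself on the neighbouring ester, so the 14-membered ring and the cis-fused α-methylene lactone form together; the (1S,2S) sense relative to C13 is expected from a macrocyclic transition state that keeps the C13 acetate and the epoxide outside the forming ring, but this is not secured by precedent.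

**Compound list**
1 | (S)-(+)-linalool, (3S)-3,7-dimethylocta-1,6-dien-3-ol | C=C[C@@](C)(O)CCC=C(C)C | starting material
2 | triethyl{[(3S)-3,7-dimethylocta-1,6-dien-3-yl]oxy}silane | C=C[C@@](C)(O[Si](CC)(CC)CC)CCC=C(C)C | intermediate
3 | secondary ozonide, triethyl{[(3S)-5-(5,5-dimethyl-1,2,4-trioxolan-3-yl)-3-methylpent-1-en-3-yl]oxy}silane (both epimers at the ring CH) | C=C[C@@](C)(O[Si](CC)(CC)CC)CCC1OOC(C)(C)O1 | intermediate
4 | (4S)-4-methyl-4-[(triethylsilyl)oxy]hex-5-enal | C=C[C@@](C)(O[Si](CC)(CC)CC)CCC=O | intermediate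
5 | ethyl 2-[bis(2,2,2-trifluoroethoxy)phosphoryl]propanoate (racemic) | CCOC(=O)C(C)P(=O)(OCC(F)(F)F)OCC(F)(F)F | starting material
6 | ethyl (2Z,6S)-2,6-dimethyl-6-[(triethylsilyl)oxy]octa-2,7-dienoate | C=C[C@@](C)(O[Si](CC)(CC)CC)CC/C=C(/C)C(=O)OCC | intermediate
7 | (2Z,6S)-2,6-dimethyl-6-[(triethylsilyl)oxy]octa-2,7-dien-1-ol | C=C[C@@](C)(O[Si](CC)(CC)CC)CC/C=C(/C)CO | intermediate
8 | [(2R,3S)-2-methyl-3-{(3S)-3-methyl-3-[(triethylsilyl)oxy]pent-4-en-1-yl}oxiran-2-yl]methanol (cis-epoxide: chain and CH2OH cis) | C=C[C@@](C)(O[Si](CC)(CC)CC)CC[C@@H]1O[C@]1(C)CO | intermediate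
9 | (2S,3S)-2-methyl-3-{(3S)-3-methyl-3-[(triethylsilyl)oxy]pent-4-en-1-yl}oxirane-2-carbaldehyde | C=C[C@@](C)(O[Si](CC)(CC)CC)CC[C@@H]1O[C@]1(C)C=O | intermediate
10 | borinate ester: 11 with OB(Ipc)2 in place of OH, Ipc = isopinocampheyl from (−)-α-pinene | C=C[C@@](C)(O[Si](CC)(CC)CC)CC[C@@H]1O[C@]1(C)[C@H](OB([C@H]2C[C@H]3C[C@@H]([C@@H]2C)C3(C)C)[C@H]2C[C@H]3C[C@@H]([C@@H]2C)C3(C)C)CC=C | intermediate
11 | (1R)-1-[(2R,3S)-2-methyl-3-{(3S)-3-methyl-3-[(triethylsilyl)oxy]pent-4-en-1-yl}oxiran-2-yl]but-3-en-1-ol | C=C[C@@](C)(O[Si](CC)(CC)CC)CC[C@@H]1O[C@]1(C)[C@H](O)CC=C | intermediate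
12 | (1R)-1-[(2S,3S)-2-methyl-3-{(3S)-3-methyl-3-[(triethylsilyl)oxy]pent-4-en-1-yl}oxiran-2-yl]but-3-en-1-yl acetate (same geometry as 11; the oxirane descriptor changes with the substituent) | C=C[C@@](C)(O[Si](CC)(CC)CC)CC[C@@H]1O[C@]1(C)[C@H](OC(C)=O)CC=C | intermediate
13 | (1R)-1-[(2S,3S)-3-[(3S)-3-hydroxy-3-methylpent-4-en-1-yl]-2-methyloxiran-2-yl]but-3-en-1-yl acetate | C=C[C@@](C)(O)CC[C@@H]1O[C@]1(C)[C@H](OC(C)=O)CC=C | intermediate
14 | methyl 2-(bromomethyl)prop-2-enoate | C=C(CBr)C(=O)OC | starting material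
15 | methyl (2Z,5R)-5-(acetyloxy)-2-(bromomethyl)-5-[(2S,3S)-3-[(3S)-3-hydroxy-3-methylpent-4-en-1-yl]-2-methyloxiran-2-yl]pent-2-enoate | C=C[C@@](C)(O)CC[C@@H]1O[C@]1(C)[C@H](OC(C)=O)C/C=C(\CBr)C(=O)OC | intermediate
16 | pent-1-en-4-yne | C=CCC#C | starting material
17 | dimethyl[(1E)-2-methylpenta-1,4-dien-1-yl]alane | C=CC/C(C)=C/[Al](C)C | intermediate
18 | lithium butyl(dimethyl)[(1E)-2-methylpenta-1,4-dien-1-yl]alanate | [Li+].C=CC/C(C)=C/[Al-](C)(C)CCCC | intermediate
19 | (2E)-3-methylhexa-2,5-dien-1-ol | C=CC/C(C)=C/CO | intermediate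
20 | (2E)-3-methylhexa-2,5-dienal | C=CC/C(C)=C/C=O | intermediate
21 | methyl (2Z,5R)-5-(acetyloxy)-2-(bromomethyl)-5-[(2S,3S)-3-[(3S,4E,7E)-3-hydroxy-3,7-dimethyl-9-oxonona-4,7-dien-1-yl]-2-methyloxiran-2-yl]pent-2-enoate | O=C/C=C(\C)C/C=C/[C@@](C)(O)CC[C@@H]1O[C@]1(C)[C@H](OC(C)=O)C/C=C(\CBr)C(=O)OC | intermediate
22 | allylchromium dichloride: 21 with CH2CrCl2 in place of CH2Br | O=C/C=C(\C)C/C=C/[C@@](C)(O)CC[C@@H]1O[C@]1(C)[C@H](OC(C)=O)C/C=C(\C[Cr](Cl)Cl)C(=O)OC | intermediate
23 | dichlorochromium alkoxide of the macrocyclic seco hydroxy ester (14-membered ring closed, methyl ester and C2–O–Cr still open; 1S,2S) | Cl[Cr](Cl)O[C@H]1/C=C(\C)C/C=C/[C@@](C)(O)CC[C@@H]2O[C@]2(C)[C@H](OC(C)=O)C[C@H]1C(=C)C(=O)OC | intermediate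
24 | (1S,2S,3E,6E,8S,11S,12S,13R)-13-acetoxy-11,12-epoxy-8-hydroxycembra-3,6,15(17)-trien-16,2-olide, CNP0288879.2 | C=C1C(=O)O[C@H]2/C=C(\C)C/C=C/[C@@](C)(O)CC[C@@H]3O[C@]3(C)[C@H](OC(C)=O)C[C@@H]12 | target

**Step count and risk**
Total steps: 13. Longest linear sequence: 11 steps (steps 1–9, 12 and 13, from (S)-linalool); steps 10–11 make the dienal branch.

Three steps most likely to fail:

Step 13. The macrocyclisation may give oligomers, or the C1/C2 pair may form with the wrong sense relative to C13, since only the syn (cis-lactone) relationship is secured by the allyl geometry. Fallback: set out from 13 and replace the reductive organochromium closure by a catalyst-controlled allylboration. Cross-metathesis of 13 with methyl 2-[(4,4,5,5-tetramethyl-1,3,2-dioxaborolan-2-yl)methyl]prop-2-enoate gives the pinacol allylboronate ester F1. A second cross-metathesis with 20 gives the boronate enal F2. F2 is then cyclised in dilute toluene with the chiral phosphoric acid (R)-TRIP: the closed chair transition state of the allylboronate gives the syn relationship, the catalyst selects the Re face of the enal, and lactonisation returns to the route at 24.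

Step 12. Cross-metathesis at the hindered tertiary vinyl carbinol with a skipped dienal may stall or isomerise the 1,4-diene. Fallback: set out from 15 and reverse the order of the two ring-forming bonds. Indium metal in THF/H2O couples 15 with 20 intermolecularly (Barbier allylation, syn) and the adduct lactonises to the acyclic cis-lactone F3, whose C1/C2 diastereomers can be separated. Ring-closing metathesis of its two terminal alkenes with the second-generation Grubbs catalyst RuCl2(H2IMes)(PCy3)(=CHPh) at high dilution then forms the C6=C7 bond intramolecularly and returns to the route at 24.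

Step 9. The activated allylic bromide may deactivate the ruthenium carbene, or selectivity between the two terminal alkenes may be poor. Fallback: set out from 13 and bring in the bromide after the metathesis. Cross-metathesis with methyl 2-(hydroxymethyl)prop-2-enoate gives the hydroxymethyl enoate F4, and Appel bromination (CBr4, PPh3, CH2Cl2, 0 °C) of its primary allylic alcohol returns to the route at 15.

**Further compounds**
F1 | step 13 | methyl (2E,5R)-5-(acetyloxy)-5-[(2S,3S)-3-[(3S)-3-hydroxy-3-methylpent-4-en-1-yl]-2-methyloxiran-2-yl]-2-[(4,4,5,5-tetramethyl-1,3,2-dioxaborolan-2-yl)methyl]pent-2-enoate (chain cis to CH2B) | C=C[C@@](C)(O)CC[C@@H]1O[C@]1(C)[C@H](OC(C)=O)C/C=C(\CB2OC(C)(C)C(C)(C)O2)C(=O)OC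
F2 | step 13 | methyl (2E,5R)-5-(acetyloxy)-5-[(2S,3S)-3-[(3S,4E,7E)-3-hydroxy-3,7-dimethyl-9-oxonona-4,7-dien-1-yl]-2-methyloxiran-2-yl]-2-[(4,4,5,5-tetramethyl-1,3,2-dioxaborolan-2-yl)methyl]pent-2-enoate | O=C/C=C(\C)C/C=C/[C@@](C)(O)CC[C@@H]1O[C@]1(C)[C@H](OC(C)=O)C/C=C(\CB2OC(C)(C)C(C)(C)O2)C(=O)OC
F3 | step 12 | (1R)-1-[(2S,3S)-3-[(3S)-3-hydroxy-3-methylpent-4-en-1-yl]-2-methyloxiran-2-yl]-2-[(2S,3S)-4-methylidene-2-[(1E)-2-methylpenta-1,4-dien-1-yl]-5-oxooxolan-3-yl]ethyl acetate | C=CC/C(C)=C/[C@@H]1OC(=O)C(=C)[C@@H]1C[C@@H](OC(C)=O)[C@@]2(C)O[C@H]2CC[C@](C)(O)C=C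
F4 | step 9 | methyl (2E,5R)-5-(acetyloxy)-2-(hydroxymethyl)-5-[(2S,3S)-3-[(3S)-3-hydroxy-3-methylpent-4-en-1-yl]-2-methyloxiran-2-yl]pent-2-enoate (chain cis to CH2OH) | C=C[C@@](C)(O)CC[C@@H]1O[C@]1(C)[C@H](OC(C)=O)C/C=C(\CO)C(=O)OC
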